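The numbers in the tables are calculated for substances that don't exist; noise was put on by code.

A flat curve tempts one to call a reaction slow, so we first ask whether green is slow at all.

common to all: catalyst 15 mol%; temperature 40 °C
- green: left-handed substrate 0.23 M; right-handed substrate 0.23 M; coupling partner 1.1 equiv; the very flask that is asked about, followed so far
- violet: left-handed substrate 0.12 M; right-handed substrate 0.12 M; coupling partner 1.1 equiv; run made earlier
- flask: left-handed substrate 0.23 M; right-handed substrate 0.23 M; coupling partner 1.10 equiv; time 2.5 d

green run (percent of the left-handed substrate and right-handed substrate together charged)

| time / h | left-handed product / % |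
|---|---|
| 4.00 | 18.0 |
| 12.0 | 16.9 |
| 20.0 | 20.4 |
| 30.0 | 19.1 |
| 50.0 | 19.6 |

violet run (percent of the left-handed substrate and right-handed substrate together charged)

| time / d | left-handed product / % |
|---|---|
| 0.208 | 10.0 |
| 0.625 | 9.2 |
| 1.25 | 8.0 |
| 1.67 | 9.3 |
| 2.50 | 6.5 |

(readings scatter by 1 percentage point)

- Saturday's: at 2.5 d take out 90% of the left-handed product then present, then wait 5.0 d
- Tuesday's: at 2.5 d add catalyst, 100% of the amount charged, then wait 5.0 d
- Friday's: at 2.5 d raise the temperature by 10 K, then wait 5.0 d
- Sunday's: at 2.5 d add coupling partner, 100% of the amount charged, then wait 5.0 d
- Wednesday's: change nothing and wait 5.0 d more

- catalyst is single-handed; left-handed substrate and right-handed substrate are mirror images of each other, charged as a racemate, each of them at the stated concentration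
- what is taken out of left-handed product is counted as made
- additions bring no volume worth counting
- the earlier runs do not show what temperature does; that part of a forecast is a guess

- left-handed product, in percent of the left-handed substrate and right-handed substrate together first charged, at 2.5 d
- the option that brings most further left-handed product ("none" if no option brings more than 2 percentage points) (Saturday's / Tuesday's / Friday's / Sunday's / Wednesday's / none)
- left-handed product present, with what was taken out counted in, in percent of the left-handed substrate and right-handed substrate together first charged, after Tuesday's
- left-handed product present, with what was taken out counted in, in percent of the left-handed substrate and right-handed substrate together first charged, after Sunday's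

1. Green reads level from 4.00 h to 50.0 h, at 18.8% of left-handed product on average. Yet 1.1 equiv of coupling partner was charged, and by that reading 62.4% of the left-handed substrate remains. So green is not slow: it has stopped.

2. Violet averages 8.60%. We suppose that coupling partner decays by a first-order loss, while each coupling partner couples at a rate proportional to [catalyst][left-handed substrate].

3. By these averages, 34.2% of the partner charged became left-handed product in green and 15.6% in violet. Made over not made gives 0.519 and 0.185. These are the capture odds, left-handed product formed per coupling partner that went elsewhere.

4. Between green and violet, [catalyst] and [left-handed substrate] both follow the charge, so on our supposition the odds should differ by 3.67. We read 2.81, and green has used more of its left-handed substrate. A dying catalyst is not excluded, but we commit to the partner's loss.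

5. Our reckoning: now 18.8%; Tuesday's brings catalyst but no coupling partner, so we keep it there. Sunday's scales the odds by the remaining substrate to 0.324, a share of 24.5%. That gains 13 percentage points, for 32.3%, so Sunday's is our best.

6. The forecast differs on both options, giving 19% now, Tuesday's as best, 30% after Tuesday's and 20% after Sunday's: “Fresh catalyst should then repeat the first burst”.

7. The flask gives 19.4% now, Sunday's as best, 19.4% after Tuesday's and 33.2% after Sunday's, beside our 32.3%.

    coupling partner + catalyst + left-handed substrate → catalyst + left-handed product (k = 0.890 M⁻² min⁻¹, Ea = 38.0 kJ mol⁻¹)
    coupling partner + catalyst + right-handed substrate → catalyst + right-handed product (k = 0.330 M⁻² min⁻¹, Ea = 48.0 kJ mol⁻¹)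
    coupling partner → decomposed reagent (k = 0.00780 min⁻¹, Ea = 100 kJ mol⁻¹)
    (constants at 40 °C)

In the flask at 0.0314 d, decay uses coupling partner 1.4 times as fast as coupling with left-handed substrate. At 1.25 d the partner, the limiting reagent, stands at 0% of its charge, with catalyst at 100%. For a neighbour charged with 9 mol% of catalyst, green's capture odds scale to 0.312, which reckons to 13.1% of left-handed product. That neighbour holds 15.2% of left-handed product at 2.50 d.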